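## Structural features

The target is a 2,3-trans-disubstituted 2,3-dihydro-1,4-benzodioxine: a 1,4-dioxane ring fused through C4 and C5 to benzene ring A. Dioxane carbon C7 bears a 4-hydroxy-3,5-dimethoxyphenyl (syringyl) ring and its neighbour C8 bears the hydroxymethyl carbon C9. C7 and C8 are adjacent stereocentres, both S, with the aryl and hydroxymethyl groups trans. O5 joins C7 to C5 and O4 joins C8 to C4; ring A also carries a methoxy group on C3, an (E)-3-hydroxyprop-1-enyl chain on C1 and hydrogens on C2 and C6. The fragile points are the free phenol para to the benzylic C7–O5 bond (quinone methide under base, benzylic cation under acid), the cinnamyl-type allylic alcohol and two electron-rich arenes. The real difficulty is not the two stereocentres but the constitution of the dioxane: two nearly equivalent catechol-type oxygens of ring A must be bonded, one to C7 and the other to C8, without the regioisomer and with the trans relationship kept. The key step exploits the substitution pattern of ring A: with hydrogens on C2 and C6 and heteroatoms on C3, C4 and C5, its six carbons divide into three two-carbon units, C5–C6, C4–C3 and C1–C2. The first two are alkynes hung on O5 and O4 of a preformed threo diol and the third is the terminal alkyne of an enyne, so one cyclotrimerisation builds ring A and the dioxane around stereocentres that already exist.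

## Logic of the disconnections

**29 from 28.** Three O–Si bonds are cut (phenol, C9–O, allylic O). Every hydroxyl that must survive strong base is silylated, so one fluoride treatment ends the route and neither acid nor oxidant meets the free phenol or the allylic alcohol. The forward step must be buffered, because the phenoxide set free stands para to the benzylic C7–O5 bond.

**28 from 27.** The C3–OMe bond is cut and replaced by C3–B. Oxygen cannot ride on that alkyne carbon through the cycloaddition (an alkyne with oxygen on both carbons is not a workable species), whereas boron can, and boron also serves as the steric marker for the regiochemistry of ring formation. The forward step must turn a hindered, ortho-oxygenated aryl boronate into a methyl ether in the presence of an alkene and three silyl ethers.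

**27 from 24 and 26.** Three bonds are cut: C4–C5, C6–C1 and C2–C3. Both rings disappear at once, leaving an acyclic bis-ether of a diol and a five-carbon enyne. Which ring A oxygen is bonded to C7 and which to C8 is then decided by which alkyne hangs on which oxygen, not by a selective alkylation of a catechol. The forward step must join three alkynes in the right sense (substituted carbon of 26 to C6, its CH to C3), leave the alkene of 26 alone, and run at room temperature because the benzylic ynol ether of 24 can rearrange on warming.

**24 from 19 and 20.** The C–B bond of the C8 arm is cut and the terminal alkyne of the C7 arm is traced back to a dichlorovinyl ether. The two arms cannot simply be finished one after the other: a boronate would not survive KH or n-BuLi, and a terminal alkyne already in place would be lithiated and borylated together with the second one. In 19 the arm that is to carry boron is therefore already a terminal alkyne and the other arm is still masked. One equivalent of base and 20 place boron, and the masked arm is unmasked in the same flask while boron is tetracoordinate. The demand is strict order of addition, exact stoichiometry and low temperature.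

**19 from 17 and 11; 17 from 15; 15 from 14; 14 from 13; 13 from 10 and 11.** The O7–C and O8–C bonds to the two-carbon units are cut back to 11. The C8 arm must reach the alkyne stage (17) before O7 is vinylated, so O7 has to be blocked while O8 reacts. In 10 and 13 it is tied to O9 in a silylene ring, which also keeps any monodentate silyl ether away from the C8 alkoxide. After the first vinylation the ring is opened (14) and O9 alone is silylated (15). The demands are that the alkoxide of 10 does not attack the ring silicon, and that the step from 17 uses one equivalent of base so that the alkyne C–H is left alone.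

**10 from 9; 9 from 8.** The two Si–O bonds of the bridge are cut and O8 regains a benzyl group. With O8 benzylated the only free diol in 8 is the 1,3-pair O7/O9, so the bridge can go on in one way only. No selective protection of two like secondary hydroxyls is asked for. The hydrogenolysis must spare the benzylic C7–O bond.

**8 from 7; 7 from 5 and 2.** The C7–C8 bond is cut (aldol), with C9 returning to the acyl carbon of an oxazolidinone imide. This is the largest simplification: one syn-selective C–C bond formation sets both stereocentres and delivers O7 as a free hydroxyl and O8 as an ether, a distinction that dihydroxylation of the corresponding alkene would not make. The demand is Z-enolate geometry and face control by the auxiliary; the (R)-auxiliary is needed for the (7S,8S) series.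

**5 from 3 and 4; 2 from 1; 26 from 25.** An N–acyl bond and two O–Si bonds lead to purchasable materials; nothing selective is required.

## Other disconnections considered

**Alternative 1:** The cut is through C8–O4 and C7–C8, giving three components: a diazoacetate (C8, C9), a ring A bromophenol that already carries the chain, and an O-acylated syringyl aldehyde. In the forward step Rh2(OAc)4 turns the diazo ester into a rhodium carbene, the phenol oxygen adds to give an oxonium ylide, and the aldehyde, activated by a chiral BINOL-derived phosphoric acid, traps it in an aldol-type step before the 1,2-proton shift. The product would be the threo ester A1.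
- In its favour: two bonds and both stereocentres arise in one catalytic operation, and ring A arrives complete, with bromine marking C5 for a later O5–C5 closure. Ring closure, hydride reduction of both esters and deprotection would finish the synthesis in well under half the steps of the chosen plan. On step economy and convergence it is clearly the better plan.
- Against it here: trapping must outrun plain O–H insertion. The 2-bromo-6-methoxyphenol is a hindered, weak nucleophile and the electron-rich aldehyde a sluggish electrophile. Both threo/erythro selectivity and enantioselectivity would rest on catalyst control for an untried pairing, and any erythro product leads to the cis ring.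
- Comparison: on structure the two plans are equal, since each fixes by construction which oxygen is bonded to C8. On mechanism the chosen plan sets its stereocentres more dependably (auxiliary aldol), but its ring-forming step is less precedented, so neither has a clear overall advantage in risk.

**Alternative 2:** The cut is the C8–O4 bond. In the forward step the C4 phenoxide of ring A, already tied to C7 through O5, opens a C8–C9 epoxide at C8 (6-exo-tet, inversion), closing the dioxane and freeing the C9 hydroxyl to give the aldehyde A2.
- In its favour: the step is stereospecific, metal-free and well precedented in type, and it releases the C9 hydroxyl without a deprotection. On precedent and on step count it is better than the chosen plan.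
- Against it here: the precursor needs the benzylic C7–O5 aryl ether as a single diastereomer next to an epoxide of the right configuration, and substitution at a benzylic carbon bearing so electron-rich a ring tends to ionise. Attack at the unhindered C9 (7-endo) competes. The two ring A oxygens must still be told apart when the C7 ether is made, and the methoxymethyl group must later be removed with acid near a cinnamyl alcohol.
- Comparison: on structure the chosen plan is better, having no exo/endo question and no catechol discrimination. On mechanism and step economy alternative 2 is better.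

**Alternative 3:** The cut is the O5–C5 bond. In the forward step zerovalent palladium from Pd2(dba)3 with a bulky di-tert-butylbiarylphosphine and Cs2CO3 inserts into the C5–Br bond, the C7 alkoxide binds, and C–O reductive elimination closes the dioxane to give the acetal A3.
- In its favour: no bond at a stereocentre is made or broken, so both centres pass through untouched, which equals the chosen plan. The reaction class is established for benzodioxanes, so on precedent it is better, and the route would be several steps shorter.
- Against it here: a secondary benzylic alkoxide on palladium can undergo beta-hydride elimination, giving ketone and reduced arene. The C8–O4 aryl ether must first be made with defined configuration, which again requires telling the two hydroxyls of a diol apart. The acetal and methoxymethyl groups call for acid at the end.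
- Comparison: structurally equal in stereochemical integrity and in the burden of differentiating the diol. On mechanism and step economy alternative 3 is better. What the chosen plan offers in return is that ring A and its substitution pattern are created rather than bought.

Key step: step 14

Remark: lignan numbering is used throughout (ring A: C1–C6, O4, O5; side chain on the syringyl ring: C7, C8, C9). Ar = 3,5-dimethoxy-4-(triisopropylsilyloxy)phenyl, TIPS = triisopropylsilyl, TBS = tert-butyldimethylsilyl, Bpin = 4,4,5,5-tetramethyl-1,3,2-dioxaborolan-2-yl. C7 and C8 are S in 24, 27 and 29 alike, so no structure needed correction; what needed repair was the order of operations on the two hydroxyls. Compounds 1, 3, 4, 11, 20 and 25 are taken as catalogue materials. The dichlorovinyl ethers are drawn (E), as anti addition to dichloroacetylene should give; the geometry is lost in the next step.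

## Steps

Step 1
Reactants: 1 syringaldehyde
Product: 2 3,5-dimethoxy-4-(triisopropylsilyloxy)benzaldehyde
Conditions: TIPSCl, imidazole, DMF, rt
Reagents that add atoms: chlorotriisopropylsilane, CC(C)[Si](Cl)(C(C)C)C(C)C
Why: Silylation of a phenol; the hindered silyl ether, flanked by two methoxy groups, should withstand KH, n-BuLi, hydrogenolysis and HF·pyridine and fall to fluoride at the end.

Step 2
Reactants: 3 (R)-4-benzyloxazolidin-2-one; 4 (benzyloxy)acetyl chloride
Product: 5 (R)-4-benzyl-3-[(benzyloxy)acetyl]oxazolidin-2-one
Conditions: Et3N, DMAP (cat.), CH2Cl2, 0 °C → rt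
Reagents that add atoms: none
Why: N-Acylation of the oxazolidinone auxiliary with an acid chloride; the benzyl group on the glycolate oxygen is what will later distinguish O8 from O7.

Step 3
Reactants: 5 (R)-4-benzyl-3-[(benzyloxy)acetyl]oxazolidin-2-one; 2 3,5-dimethoxy-4-(triisopropylsilyloxy)benzaldehyde
Product: 7 (4R)-4-benzyl-3-[(2R,3S)-3-Ar-2-(benzyloxy)-3-hydroxypropanoyl]oxazolidin-2-one, via boron enolate 6 (not isolated)
Conditions: Bu2BOTf, Et3N, CH2Cl2, −78 → 0 °C; then 2, −78 → 0 °C; pH 7 buffer, MeOH, H2O2, 0 °C
Reagents that add atoms: none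
Why: Evans syn-aldol reaction: the Z-boron enolate reacts through a Zimmerman–Traxler chair with the aldehyde on the face away from the benzyl group of the (R)-auxiliary, which should set C7 and C8 together in the threo (future 7S,8S) sense. O7 leaves the step as a free hydroxyl and O8 as a benzyl ether.

Step 4
Reactants: 7 (4R)-4-benzyl-3-[(2R,3S)-3-Ar-2-(benzyloxy)-3-hydroxypropanoyl]oxazolidin-2-one
Product: 8 (1S,2S)-1-Ar-2-(benzyloxy)propane-1,3-diol
Conditions: LiBH4, MeOH (1 equiv), THF, 0 °C
Reagents that add atoms: none
Why: Reductive cleavage of the N-acyl oxazolidinone to the primary alcohol (C9) with recovery of the auxiliary; no base strong enough to epimerise C8 is present.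

Step 5
Reactants: 8 (1S,2S)-1-Ar-2-(benzyloxy)propane-1,3-diol
Product: 9 (4S,5S)-4-Ar-5-(benzyloxy)-2,2-di-tert-butyl-1,3,2-dioxasilinane
Conditions: t-Bu2Si(OTf)2, 2,6-lutidine, CH2Cl2, 0 °C
Reagents that add atoms: di-tert-butylsilyl bis(trifluoromethanesulfonate), CC(C)(C)[Si](OS(=O)(=O)C(F)(F)F)(OS(=O)(=O)C(F)(F)F)C(C)(C)C
Why: Cyclic silylene protection of a 1,3-diol; with O8 benzylated only O7 and O9 can be bridged, giving a six-membered ring with the aryl group equatorial.

Step 6
Reactants: 9 (4S,5S)-4-Ar-5-(benzyloxy)-2,2-di-tert-butyl-1,3,2-dioxasilinane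
Product: 10 (4S,5S)-4-Ar-2,2-di-tert-butyl-1,3,2-dioxasilinan-5-ol
Conditions: H2 (1 atm), Pd/C, EtOAc, rt
Reagents that add atoms: none
Why: Hydrogenolysis of the benzyl ether; there is no alkene or alkyne yet, and the benzylic C7–O bond (a silyl ether in a neutral solvent) should be cleaved far more slowly than the O-benzyl group.

Step 7
Reactants: 10 (4S,5S)-4-Ar-2,2-di-tert-butyl-1,3,2-dioxasilinan-5-ol; 11 trichloroethylene
Product: 13 (4S,5S)-4-Ar-2,2-di-tert-butyl-5-[(E)-1,2-dichloroethenyloxy]-1,3,2-dioxasilinane, via potassium alkoxide 12 (not isolated)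
Conditions: KH, THF, 0 °C; then 11, −50 °C → rt
Reagents that add atoms: none
Why: Dichlorovinyl ether formation: the alkoxide adds to dichloroacetylene generated in the flask from 11. The only silicon within reach is locked in the di-tert-butylsilylene ring (transfer would need a strained bicyclic silicate), so silyl migration to the alkoxide is not expected.

Step 8
Reactants: 13 (4S,5S)-4-Ar-2,2-di-tert-butyl-5-[(E)-1,2-dichloroethenyloxy]-1,3,2-dioxasilinane
Product: 14 (1S,2S)-1-Ar-2-[(E)-1,2-dichloroethenyloxy]propane-1,3-diol
Conditions: HF·pyridine, pyridine, THF, 0 °C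
Reagents that add atoms: none
Why: Fluoride cleavage of the silylene under non-basic conditions, so that no alkoxide is generated next to the dichlorovinyl ether; the chlorine-deactivated enol ether and the aryl silyl ether should survive.

Step 9
Reactants: 14 (1S,2S)-1-Ar-2-[(E)-1,2-dichloroethenyloxy]propane-1,3-diol
Product: 15 (1S,2S)-1-Ar-2-[(E)-1,2-dichloroethenyloxy]-3-(triisopropylsilyloxy)propan-1-ol
Conditions: TIPSCl (1.1 equiv), imidazole, CH2Cl2, 0 °C
Reagents that add atoms: chlorotriisopropylsilane, CC(C)[Si](Cl)(C(C)C)C(C)C
Why: Selective silylation of the primary C9 hydroxyl; the bulky silyl chloride should leave the secondary benzylic C7 hydroxyl free.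

Step 10
Reactants: 15 (1S,2S)-1-Ar-2-[(E)-1,2-dichloroethenyloxy]-3-(triisopropylsilyloxy)propan-1-ol
Product: 17 (1S,2S)-1-Ar-2-(ethynyloxy)-3-(triisopropylsilyloxy)propan-1-ol, via dilithio species 16 (not isolated)
Conditions: n-BuLi (3.3 equiv), THF, −78 → −40 °C; then H2O, −78 °C
Reagents that add atoms: none
Why: Conversion of a dichlorovinyl ether into an ynol ether by elimination and chlorine–lithium exchange (two n-BuLi; a third deprotonates the C7 hydroxyl), then protonation. No boron is present and O7 is not yet vinylated, so only the C8 arm becomes an alkyne.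

Step 11
Reactants: 17 (1S,2S)-1-Ar-2-(ethynyloxy)-3-(triisopropylsilyloxy)propan-1-ol; 11 trichloroethylene
Product: 19 [(2S,3S)-3-Ar-3-[(E)-1,2-dichloroethenyloxy]-2-(ethynyloxy)propoxy]triisopropylsilane, via potassium alkoxide 18 (not isolated)
Conditions: KH (1.05 equiv), THF, −20 °C; then 11, −50 → 0 °C
Reagents that add atoms: none
Why: Second dichlorovinyl ether formation: one equivalent of KH takes the hydroxyl proton, far more acidic than the alkyne C–H, and the alkoxide adds to dichloroacetylene. The C7 arm is thereby stored in its base-stable masked form while the C8 arm stays a terminal alkyne.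

Step 12
Reactants: 19 [(2S,3S)-3-Ar-3-[(E)-1,2-dichloroethenyloxy]-2-(ethynyloxy)propoxy]triisopropylsilane; 20 2-isopropoxy-4,4,5,5-tetramethyl-1,3,2-dioxaborolane
Product: 24 [(2S,3S)-3-Ar-3-(ethynyloxy)-2-[(Bpin)ethynyloxy]propoxy]triisopropylsilane (threo bis-ynol ether with the C8 arm borylated), via C8 lithium acetylide 21 (not isolated), via isopropoxy borate 22 (not isolated), via borate acetylide 23 (not isolated)
Conditions: n-BuLi (1.0 equiv), THF, −78 °C; 20 (1.05 equiv), −78 °C; n-BuLi (2.2 equiv), −78 → −45 °C; HCl in Et2O (2.1 equiv), −78 °C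
Reagents that add atoms: none
Why: Lithiation of a terminal alkyne with borate-ester trapping, followed by the dichlorovinyl-ether-to-acetylide elimination on the other arm, both standard operations. Run in this order, boron is held as a tetracoordinate isopropoxy borate with no vacant orbital for n-BuLi while the C7 arm is unmasked, and one stoichiometric acid quench protonates the C7 acetylide and strips isopropoxide from boron.

Step 13
Reactants: 25 (E)-pent-2-en-4-yn-1-ol
Product: 26 (E)-tert-butyldimethyl(pent-2-en-4-ynyloxy)silane
Conditions: TBSCl, imidazole, CH2Cl2, 0 °C → rt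
Reagents that add atoms: tert-butylchlorodimethylsilane, CC(C)(C)[Si](C)(C)Cl
Why: Silylation of a primary allylic alcohol, so that no hydroxyl meets the ruthenium catalyst or the boronate.

Step 14
Reactants: 24 threo bis-ynol ether with the C8 arm borylated; 26 (E)-tert-butyldimethyl(pent-2-en-4-ynyloxy)silane
Product: 27 (7S,8S)-trans-benzodioxane with Bpin on C3, (E)-3-(TBS-oxy)prop-1-enyl on C1, Ar on C7 and CH2OTIPS on C8
Conditions: Cp*RuCl(cod) (10 mol%), 26 (3 equiv), ClCH2CH2Cl, rt, 24 added over 4 h
Reagents that add atoms: none
Why: Proposed new method: the Cp*RuCl fragment (divalent ruthenium, cod lost) binds the two ynol ether alkynes of 24 and couples them oxidatively to a tetravalent ruthenacyclopentadiene, which forms C4–C5 and thereby closes the 1,4-dioxane as the six-membered ring fused to the metallacycle (metal-templated closure over the four-atom O–C–C–O tether); the terminal alkyne of 26 then coordinates and inserts, and reductive elimination forms C6–C1 and C2–C3, closing benzene ring A as a formal (2+2+2) cycloaddition and returning divalent ruthenium. The closest known reaction type is the Cp*RuCl(cod)-catalysed cycloaddition of unsymmetrical tethered diynes, alkynylboronate-terminated ones included, with terminal alkynes, together with cyclotrimerisations that accept ynol ethers; a diyne whose tether oxygens sit directly on both alkynes and which carries boron on one of them has not been tried. No stereocentre is formed: C7 and C8 lie outside the reacting atoms and are carried through unchanged, so the trans ring follows from the threo diol. The step needs the substituent of 26 to end meta to boron; the bulky pinacol boronate on ruthenacycle carbon C3 should steer the unsubstituted CH end of 26 next to it and the substituted carbon to the unhindered C6 side. It also needs reaction at the alkyne and not the alkene of 26, which the alkyne preference of the Cp*RuCl fragment and the E-disubstituted alkene should secure, and cross-coupling over diyne self-coupling, which slow addition of 24 into excess 26 favours. Room temperature keeps the benzylic ynol ether of 24 from sigmatropic rearrangement before it is consumed.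

Step 15
Reactants: 27 (7S,8S)-trans-benzodioxane with Bpin on C3
Product: 28 (7S,8S)-trans-benzodioxane with methoxy on C3, (E)-3-(TBS-oxy)prop-1-enyl on C1, Ar on C7 and CH2OTIPS on C8
Conditions: Cu(OAc)2 (2 equiv), DMAP, MeOH/CH2Cl2, 4 Å sieves, air, rt
Reagents that add atoms: methanol, CO
Why: Chan–Lam coupling of an aryl boronate with methanol: transmetalation to divalent copper, oxidation and C–O reductive elimination. The alkene and the silyl ethers should not react under these conditions.

Step 16
Reactants: 28 (7S,8S)-trans-benzodioxane with methoxy on C3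
Product: 29 4-[(2S,3S)-3-(hydroxymethyl)-7-[(E)-3-hydroxyprop-1-enyl]-5-methoxy-2,3-dihydro-1,4-benzodioxin-2-yl]-2,6-dimethoxyphenol (target)
Conditions: Bu4NF, AcOH, THF, 0 °C → rt
Reagents that add atoms: none
Why: Fluoride cleavage of the three silyl ethers; acetic acid keeps the liberated phenol, para to the benzylic C7–O5 bond, from opening the dioxane through a quinone methide. Even if that happened, reclosure could only return the favoured trans ring, since C8 is untouched.

## Compound list

1 | syringaldehyde | COc1cc(C=O)cc(OC)c1O | starting material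
2 | 3,5-dimethoxy-4-(triisopropylsilyloxy)benzaldehyde | COc1cc(C=O)cc(OC)c1O[Si](C(C)C)(C(C)C)C(C)C | intermediate
3 | (R)-4-benzyloxazolidin-2-one | O=C1OC[C@@H](Cc2ccccc2)N1 | starting material
4 | (benzyloxy)acetyl chloride | O=C(Cl)COCc1ccccc1 | starting material
5 | (R)-4-benzyl-3-[(benzyloxy)acetyl]oxazolidin-2-one | O=C(COCc1ccccc1)N1C(=O)OC[C@H]1Cc1ccccc1 | intermediate
6 | (Z)-dibutylboron enolate of 5 | CCCCB(CCCC)O/C(=C\OCc1ccccc1)N1C(=O)OC[C@H]1Cc1ccccc1 | intermediate (not isolated)
7 | (4R)-4-benzyl-3-[(2R,3S)-3-Ar-2-(benzyloxy)-3-hydroxypropanoyl]oxazolidin-2-one | COc1cc(cc(OC)c1O[Si](C(C)C)(C(C)C)C(C)C)[C@H](O)[C@@H](OCc1ccccc1)C(=O)N1C(=O)OC[C@H]1Cc1ccccc1 | intermediate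
8 | (1S,2S)-1-Ar-2-(benzyloxy)propane-1,3-diol | COc1cc(cc(OC)c1O[Si](C(C)C)(C(C)C)C(C)C)[C@H](O)[C@@H](OCc1ccccc1)CO | intermediate
9 | (4S,5S)-4-Ar-5-(benzyloxy)-2,2-di-tert-butyl-1,3,2-dioxasilinane | COc1cc(cc(OC)c1O[Si](C(C)C)(C(C)C)C(C)C)[C@@H]1O[Si](C(C)(C)C)(C(C)(C)C)OC[C@@H]1OCc1ccccc1 | intermediate
10 | (4S,5S)-4-Ar-2,2-di-tert-butyl-1,3,2-dioxasilinan-5-ol | COc1cc(cc(OC)c1O[Si](C(C)C)(C(C)C)C(C)C)[C@@H]1O[Si](C(C)(C)C)(C(C)(C)C)OC[C@@H]1O | intermediate
11 | trichloroethylene | ClC=C(Cl)Cl | starting material
12 | potassium alkoxide of 10 | COc1cc(cc(OC)c1O[Si](C(C)C)(C(C)C)C(C)C)[C@@H]1O[Si](C(C)(C)C)(C(C)(C)C)OC[C@@H]1O[K] | intermediate (not isolated)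
13 | (4S,5S)-4-Ar-2,2-di-tert-butyl-5-[(E)-1,2-dichloroethenyloxy]-1,3,2-dioxasilinane | COc1cc(cc(OC)c1O[Si](C(C)C)(C(C)C)C(C)C)[C@@H]1O[Si](C(C)(C)C)(C(C)(C)C)OC[C@@H]1O/C(Cl)=C\Cl | intermediate
14 | (1S,2S)-1-Ar-2-[(E)-1,2-dichloroethenyloxy]propane-1,3-diol | COc1cc(cc(OC)c1O[Si](C(C)C)(C(C)C)C(C)C)[C@H](O)[C@@H](O/C(Cl)=C\Cl)CO | intermediate
15 | (1S,2S)-1-Ar-2-[(E)-1,2-dichloroethenyloxy]-3-(triisopropylsilyloxy)propan-1-ol | COc1cc(cc(OC)c1O[Si](C(C)C)(C(C)C)C(C)C)[C@H](O)[C@@H](O/C(Cl)=C\Cl)CO[Si](C(C)C)(C(C)C)C(C)C | intermediate
16 | dilithio species from 15 (C7 lithium alkoxide, C8 lithium alkoxyacetylide) | COc1cc(cc(OC)c1O[Si](C(C)C)(C(C)C)C(C)C)[C@H](O[Li])[C@@H](OC#C[Li])CO[Si](C(C)C)(C(C)C)C(C)C | intermediate (not isolated)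
17 | (1S,2S)-1-Ar-2-(ethynyloxy)-3-(triisopropylsilyloxy)propan-1-ol | COc1cc(cc(OC)c1O[Si](C(C)C)(C(C)C)C(C)C)[C@H](O)[C@@H](OC#C)CO[Si](C(C)C)(C(C)C)C(C)C | intermediate
18 | potassium alkoxide of 17 | COc1cc(cc(OC)c1O[Si](C(C)C)(C(C)C)C(C)C)[C@H](O[K])[C@@H](OC#C)CO[Si](C(C)C)(C(C)C)C(C)C | intermediate (not isolated)
19 | [(2S,3S)-3-Ar-3-[(E)-1,2-dichloroethenyloxy]-2-(ethynyloxy)propoxy]triisopropylsilane | COc1cc(cc(OC)c1O[Si](C(C)C)(C(C)C)C(C)C)[C@H](O/C(Cl)=C\Cl)[C@@H](OC#C)CO[Si](C(C)C)(C(C)C)C(C)C | intermediate
20 | 2-isopropoxy-4,4,5,5-tetramethyl-1,3,2-dioxaborolane | CC(C)OB1OC(C)(C)C(C)(C)O1 | starting material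
21 | C8 lithium acetylide of 19 | COc1cc(cc(OC)c1O[Si](C(C)C)(C(C)C)C(C)C)[C@H](O/C(Cl)=C\Cl)[C@@H](OC#C[Li])CO[Si](C(C)C)(C(C)C)C(C)C | intermediate (not isolated)
22 | lithium isopropoxy(pinacolato)borate on the C8 alkyne, C7 arm still dichlorovinyl | [Li+].COc1cc(cc(OC)c1O[Si](C(C)C)(C(C)C)C(C)C)[C@H](O/C(Cl)=C\Cl)[C@@H](OC#C[B-]1(OC(C)C)OC(C)(C)C(C)(C)O1)CO[Si](C(C)C)(C(C)C)C(C)C | intermediate (not isolated)
23 | the same borate with the C7 arm as lithium acetylide | [Li+].COc1cc(cc(OC)c1O[Si](C(C)C)(C(C)C)C(C)C)[C@H](OC#C[Li])[C@@H](OC#C[B-]1(OC(C)C)OC(C)(C)C(C)(C)O1)CO[Si](C(C)C)(C(C)C)C(C)C | intermediate (not isolated)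
24 | [(2S,3S)-3-Ar-3-(ethynyloxy)-2-[(Bpin)ethynyloxy]propoxy]triisopropylsilane (threo bis-ynol ether, C8 arm borylated) | COc1cc(cc(OC)c1O[Si](C(C)C)(C(C)C)C(C)C)[C@H](OC#C)[C@@H](OC#CB1OC(C)(C)C(C)(C)O1)CO[Si](C(C)C)(C(C)C)C(C)C | intermediate
25 | (E)-pent-2-en-4-yn-1-ol | C#C/C=C/CO | starting material
26 | (E)-tert-butyldimethyl(pent-2-en-4-ynyloxy)silane | C#C/C=C/CO[Si](C)(C)C(C)(C)C | intermediate
27 | (7S,8S)-trans-benzodioxane: Bpin on C3, (E)-3-(TBS-oxy)prop-1-enyl on C1, Ar on C7, CH2OTIPS on C8 | COc1cc(cc(OC)c1O[Si](C(C)C)(C(C)C)C(C)C)[C@@H]1Oc2cc(/C=C/CO[Si](C)(C)C(C)(C)C)cc(B3OC(C)(C)C(C)(C)O3)c2O[C@H]1CO[Si](C(C)C)(C(C)C)C(C)C | intermediate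
28 | (7S,8S)-trans-benzodioxane: methoxy on C3, (E)-3-(TBS-oxy)prop-1-enyl on C1, Ar on C7, CH2OTIPS on C8 | COc1cc(cc(OC)c1O[Si](C(C)C)(C(C)C)C(C)C)[C@@H]1Oc2cc(/C=C/CO[Si](C)(C)C(C)(C)C)cc(OC)c2O[C@H]1CO[Si](C(C)C)(C(C)C)C(C)C | intermediate
29 | 4-[(2S,3S)-3-(hydroxymethyl)-7-[(E)-3-hydroxyprop-1-enyl]-5-methoxy-2,3-dihydro-1,4-benzodioxin-2-yl]-2,6-dimethoxyphenol | COc1cc([C@@H]2Oc3cc(/C=C/CO)cc(OC)c3O[C@H]2CO)cc(OC)c1O | target

## Step count and least certain steps

Total step count: 16. Longest linear sequence: 14 (steps 1, 3 to 12, 14 to 16); steps 2 and 13 are side branches.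

**Step 14 (key step).** The oxidative coupling may not start, because the boryl ynol ether binds ruthenium poorly or the terminal ynol ether diverts the catalyst into vinylidene or carbene formation. Regiocontrol may leak, placing the substituent ortho to boron. The enyne may oligomerise with itself, the boronate may be lost by protodeboronation, and the benzylic ynol ether may rearrange before it cyclises.
Fallback (known chemistry; sets out from 2, returns at 29): ring A is brought in ready-made and the dioxane is closed by palladium-catalysed aryl etherification. 5-Bromovanillin and Ph3P=CHCO2Et give ethyl (E)-3-(3-bromo-4-hydroxy-5-methoxyphenyl)acrylate F1. Compound 3 and bromoacetyl bromide give (R)-4-benzyl-3-(bromoacetyl)oxazolidin-2-one F2, and F1 is O-alkylated by F2 (K2CO3, acetone) to the ring A aryloxyacetyl imide F3. Evans syn-aldol reaction of F3 with 2 (Bu2BOTf, Et3N) should give the threo aldol adduct F4 with the C8–O4 bond and both stereocentres in place. LiBH4 at 0 °C, which reduces the imide faster than the conjugated ester, gives the 1,3-diol F5, and TIPSCl/imidazole gives the C9 silyl ether F6. Pd(OAc)2, a di-tert-butylbiarylphosphine and Cs2CO3 in toluene then close O5–C5 to the benzodioxane enoate F7. i-Bu2AlH reduces F7 to the allylic alcohol F8, and Bu4NF/AcOH gives 29.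

**Step 12.** Isopropoxide may dissociate from the borate during the second lithiation, letting n-BuLi add to boron or boron move between acetylides. The first deprotonation may not be fully selective for the alkyne C–H, and a slight excess of acid in the quench may hydrate an ynol ether.
Fallback (sets out from 19, returns at 24): both arms are made terminal and boron is introduced without discrimination, so that n-BuLi and boron never share a flask. n-BuLi (2.2 equiv) then water converts 19 into the bis-terminal diyne F9. LiN(SiMe3)2 (1.0 equiv), 20 and HCl in Et2O then give a statistical mixture of 24, its C7-borylated isomer F10, the diborylated diyne F11 and unchanged F9. Compound 24 is separated by chromatography, F9 is recycled, and F10 and F11 are returned to F9 by protodeboronation with K2CO3/MeOH.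

**Step 11.** KH may deprotonate the alkyne C–H as well as the hydroxyl, or the C7 alkoxide may add to the neighbouring ynol ether before it meets dichloroacetylene.
Fallback (sets out from 15, returns at 19): the alkyne C–H is capped before the second alkoxide is made. The dilithio species from 15 and n-BuLi is quenched with Me3SiCl to the C,O-bis(trimethylsilyl) compound F12. Brief K2CO3/MeOH at −20 °C cleaves only the silyl ether, giving the alkynylsilane alcohol F13. KH and 11 give the silyl-capped dichlorovinyl ether F14, and K2CO3/MeOH at room temperature removes the alkyne cap to give 19.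

**Step 15.** Protodeboronation may outrun C–O coupling at the hindered, doubly ortho-oxygenated boronate, and basic methanol may slowly cleave the aryl silyl ether.
Fallback (sets out from 27, returns at 28): NaBO3·4H2O in THF/water oxidises the boronate to the C3 phenol F15, and MeI with K2CO3 in acetone methylates it to 28. This costs one more step; both operations are standard.

## Further compounds

F1 | step 14 | ethyl (E)-3-(3-bromo-4-hydroxy-5-methoxyphenyl)acrylate | CCOC(=O)/C=C/c1cc(Br)c(O)c(OC)c1
F2 | step 14 | (R)-4-benzyl-3-(bromoacetyl)oxazolidin-2-one | O=C(CBr)N1C(=O)OC[C@H]1Cc1ccccc1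
F3 | step 14 | ring A aryloxyacetyl imide | CCOC(=O)/C=C/c1cc(Br)c(OCC(=O)N2C(=O)OC[C@H]2Cc2ccccc2)c(OC)c1
F4 | step 14 | threo aldol adduct | COc1cc(cc(OC)c1O[Si](C(C)C)(C(C)C)C(C)C)[C@H](O)[C@@H](Oc1c(Br)cc(/C=C/C(=O)OCC)cc1OC)C(=O)N1C(=O)OC[C@H]1Cc1ccccc1
F5 | step 14 | 1,3-diol | COc1cc(cc(OC)c1O[Si](C(C)C)(C(C)C)C(C)C)[C@H](O)[C@@H](Oc1c(Br)cc(/C=C/C(=O)OCC)cc1OC)CO
F6 | step 14 | C9 silyl ether | COc1cc(cc(OC)c1O[Si](C(C)C)(C(C)C)C(C)C)[C@H](O)[C@@H](Oc1c(Br)cc(/C=C/C(=O)OCC)cc1OC)CO[Si](C(C)C)(C(C)C)C(C)C
F7 | step 14 | benzodioxane enoate | COc1cc(cc(OC)c1O[Si](C(C)C)(C(C)C)C(C)C)[C@@H]1Oc2cc(/C=C/C(=O)OCC)cc(OC)c2O[C@H]1CO[Si](C(C)C)(C(C)C)C(C)C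
F8 | step 14 | allylic alcohol | COc1cc(cc(OC)c1O[Si](C(C)C)(C(C)C)C(C)C)[C@@H]1Oc2cc(/C=C/CO)cc(OC)c2O[C@H]1CO[Si](C(C)C)(C(C)C)C(C)C
F9 | step 12 | bis-terminal diyne | COc1cc(cc(OC)c1O[Si](C(C)C)(C(C)C)C(C)C)[C@H](OC#C)[C@@H](OC#C)CO[Si](C(C)C)(C(C)C)C(C)C
F10 | step 12 | C7-borylated isomer | COc1cc(cc(OC)c1O[Si](C(C)C)(C(C)C)C(C)C)[C@H](OC#CB1OC(C)(C)C(C)(C)O1)[C@@H](OC#C)CO[Si](C(C)C)(C(C)C)C(C)C
F11 | step 12 | diborylated diyne | COc1cc(cc(OC)c1O[Si](C(C)C)(C(C)C)C(C)C)[C@H](OC#CB1OC(C)(C)C(C)(C)O1)[C@@H](OC#CB1OC(C)(C)C(C)(C)O1)CO[Si](C(C)C)(C(C)C)C(C)C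
F12 | step 11 | C,O-bis(trimethylsilyl) compound | COc1cc(cc(OC)c1O[Si](C(C)C)(C(C)C)C(C)C)[C@H](O[Si](C)(C)C)[C@@H](OC#C[Si](C)(C)C)CO[Si](C(C)C)(C(C)C)C(C)C
F13 | step 11 | alkynylsilane alcohol | COc1cc(cc(OC)c1O[Si](C(C)C)(C(C)C)C(C)C)[C@H](O)[C@@H](OC#C[Si](C)(C)C)CO[Si](C(C)C)(C(C)C)C(C)C
F14 | step 11 | silyl-capped dichlorovinyl ether | COc1cc(cc(OC)c1O[Si](C(C)C)(C(C)C)C(C)C)[C@H](O/C(Cl)=C\Cl)[C@@H](OC#C[Si](C)(C)C)CO[Si](C(C)C)(C(C)C)C(C)C
F15 | step 15 | C3 phenol | COc1cc(cc(OC)c1O[Si](C(C)C)(C(C)C)C(C)C)[C@@H]1Oc2cc(/C=C/CO[Si](C)(C)C(C)(C)C)cc(O)c2O[C@H]1CO[Si](C(C)C)(C(C)C)C(C)C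
A1 | alternative 1 | ethyl (2R,3S)-2-[2-bromo-4-[(E)-3-ethoxy-3-oxoprop-1-enyl]-6-methoxyphenoxy]-3-[3,5-dimethoxy-4-(pivaloyloxy)phenyl]-3-hydroxypropanoate (threo ester) | COc1cc(cc(OC)c1OC(=O)C(C)(C)C)[C@H](O)[C@@H](Oc1c(Br)cc(/C=C/C(=O)OCC)cc1OC)C(=O)OCC
A2 | alternative 2 | (7S,8S)-trans-benzodioxane with formyl on C1, methoxy on C3, free C9 hydroxyl and 3,5-dimethoxy-4-(methoxymethoxy)phenyl on C7 | COCOc1c(OC)cc(cc1OC)[C@@H]1Oc2cc(C=O)cc(OC)c2O[C@H]1CO
A3 | alternative 3 | (7S,8S)-trans-benzodioxane with dimethoxymethyl on C1, methoxy on C3, CH2OTBS on C8 and 3,5-dimethoxy-4-(methoxymethoxy)phenyl on C7 | COCOc1c(OC)cc(cc1OC)[C@@H]1Oc2cc(C(OC)OC)cc(OC)c2O[C@H]1CO[Si](C)(C)C(C)(C)C
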